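Amounts first: south-east holds 18 mM of starting material against 17.1 mM of activator, and what is wanted is the share of that charge which ends as ring when the activator arrives slowly.

| flask | starting material | activator | protic impurity | temperature | remark | time |
|---|---|---|---|---|---|---|
| autumn | 18 mM | 17.1 mM | 18 mM | 85 °C | run made earlier |  |
| dawn | 18 mM | 11 mM | 18 mM | 100 °C | run made earlier |  |
| summer | 18 mM | 26 mM | 18 mM | 85 °C | run made earlier |  |
| midnight | 9 mM | 17.1 mM | 18 mM | 100 °C | run made earlier |  |
| east | 18 mM (in portions, 2, over 3.0 d) | 17.1 mM | 18.0 mM | 100 °C | first portion at the start, last at 3.0 d | 8.0 d |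
| north | 18 mM | 17.1 mM | 18.0 mM |  | everything together at the start at 80 °C, warmed to 100 °C at 3.0 d | 8.0 d |
| south | 18 mM | 17.1 mM (fed, over 8.0 h) | 18.0 mM | 100 °C | all else is in the flask from the start; the feed brings no volume worth counting | 8.0 d |
| south-west | 18 mM | 17.1 mM | 18.0 mM | 100 °C | everything together at the start | 8.0 d |
| south-east | 18 mM | 17.1 mM (fed, over 3.0 d) | 18.0 mM |  | the addition at 80 °C, then warmed to 100 °C; the feed brings no volume worth counting | 8.0 d |
| west | 18 mM (fed, over 3.0 d) | 17.1 mM | 18.0 mM | 100 °C | all else is in the flask from the start; the feed brings no volume worth counting | 8.0 d |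

| run | time / d | ring / % |
|---|---|---|
| autumn | 1.04 | 13 |
| autumn | 4.00 | 33 |
| autumn | 6.00 | 25 |
| autumn | 8.00 | 30 |
| autumn | 12.0 | 31 |
| autumn | 15.0 | 30 |
| dawn | 0.417 | 12 |
| dawn | 1.25 | 23 |
| dawn | 2.50 | 21 |
| dawn | 4.00 | 26 |
| dawn | 5.00 | 25 |
| dawn | 6.00 | 22 |
| summer | 0.833 | 19 |
| summer | 2.50 | 33 |
| summer | 5.00 | 37 |
| summer | 8.00 | 39 |
| summer | 10.0 | 38 |
| summer | 12.0 | 37 |
| midnight | 1.25 | 41 |
| midnight | 2.50 | 45 |
| midnight | 4.00 | 47 |
| midnight | 5.00 | 42 |
| midnight | 6.00 | 44 |

(standard deviation of a reading: 2 percentage points)



- the flask with the highest amount of ring, in percent of the starting material charged ("all alike" if they lie within 1.5 percentage points) (east / north / south / south-west / south-east / west / all alike)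
- final ring, as a percentage of the starting material charged, in east
- final ring, as a percentage of the starting material charged, in north
- final ring, as a percentage of the starting material charged, in south
- final ring, as a percentage of the starting material charged, in south-west
- final ring, as a percentage of the starting material charged, in south-east
- final ring, as a percentage of the starting material charged, in west

Dividing the rate of the ring route by the rate of the loss route removes time. If ring grows with [starting material][activator] and loss with [starting material] squared, the ring share depends on one ratio:

ring share = ρ / (ρ + [starting material]/[activator])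

The midnight readings average 43.8%, and with mean [starting material] taken as half its charge they give 0.205 for ρ, the value of [starting material]/[activator] at which ring and loss take equal shares, a selectivity factor.

Two extreme versions of south-east can then be reckoned, and this reckoning is my own:

activator all present throughout: ρ / (ρ + 0.5·18 mM / 17.1 mM) = 28.0%

mean [activator] also half its charge: ρ / (ρ + 18 mM / 17.1 mM) = 16.3%

The first sits near the autumn plateau reading of 31%, a run that did not enter ρ. South-east is placed between the two as an estimate: its activator is fed from nothing over 3.0 d, so the amount added stands on average over that feed at half the charge, as in the second version, while after the feed the whole charge has gone in, as in the first.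

The forecast named west as best and gave 43% for east, 30% for north, 21% for south, 31% for south-west, 20% for south-east and 55% for west, adding “Activator consumption is the main uncertainty.”

The flasks give 34.9% for east, 29.4% for north, 29.3% for south, 32.1% for south-west, 25.8% for south-east and 36.4% for west, so west stands highest.

    starting material + activator → activated form (k = 0.00130 /M/s, Ea = 81.0 kJ/mol)
    activated form → ring (k = 9.80 × 10⁻⁵ /s, Ea = 107 kJ/mol)
    starting material + activated form → open dimer (k = 0.00290 /M/s, Ea = 75.0 kJ/mol)
    starting material + protic impurity → quenched substrate (k = 8.10 × 10⁻⁴ /M/s, Ea = 92.0 kJ/mol)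
    starting material + ring → side product (k = 8.70 × 10⁻⁴ /M/s, Ea = 63.0 kJ/mol)
    2 starting material → homo dimer (k = 1.40 × 10⁻⁴ /M/s, Ea = 98.0 kJ/mol)
    (constants at 100 °C)

South-east ends inside the reckoned range, above 16.3% and below 28.0%. At 1.23 d in south-east, activated form goes to ring 1.6 times as fast as to open dimer, and starting material has a half-life of 3.7 d by quenching against 81 d by attack on ring. The loss lumped into ρ stands at the end in south-east chiefly as quenched substrate, 41.9%.

For south-east with 11 mM of starting material, ρ gives between 24.2% and 38.9%; that flask computes to 32.0%.

The runs are calculated on assumed constants, noise included.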